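**Plan**

- Retrosynthesis: open lactone A at O1–C2 and remove all O-methyl groups; cut lactone B at C3'–C4' and O1'–C2' (enolate plus ortho-quinone methide); cut benzene ring A at C5–C6 (Claisen/Dieckmann closure of a 3,5-dioxoheptanedioate); cut that chain between its malonyl carbonyl and a four-carbon dienol ether; cut C3–C4 (Michael addition).
- Forward: C3–C4 bond by organocatalytic Michael addition; chain joined to the triketide diester; benzene ring A closed (key step); lactone B annulated onto C3'; lactone A closed last in the global deprotection.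
- Enabling feature: benzene ring A (C4a, C5, C6, C7, C8, C8a) bears oxygen on C5, C7 and C8a, the alternating pattern of a folded triketide whose chain C2 (later C4a) hangs on stereocentre C4.
- Stereochemistry: C3 and C4 from the (R)-diphenylprolinol silyl ether (syn Michael adduct, which becomes the trans lactone A); C3' from (S)-4-benzyl-1,3-oxazolidin-2-one; C4' from the chelated Z-enolate/E-methide transition state (cis lactone B).

Key step: step 9

Assumption: the malonate carbon created in step 5 (later C4a) is carried as a mixture of epimers, and 1,2,3,4-tetramethoxybenzene is taken as purchasable; unprimed locants belong to the 5,7-dihydroxychromanone unit (ring A, lactone A), primed locants to the tetrahydroxychromanone unit (ring B, lactone B).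

**Route**

Step 1
Reactants: 1 4-methoxybenzaldehyde; 2 Meldrum's acid (2,2-dimethyl-1,3-dioxane-4,6-dione)
Product: 3 5-(4-methoxybenzylidene)-2,2-dimethyl-1,3-dioxane-4,6-dione
Conditions: H2O, 75 °C
Reagents that add atoms: none
Why: Knoevenagel condensation of the strongly C–H acidic dione with an aromatic aldehyde runs without catalyst in hot water and gives a symmetrical, very electrophilic acceptor that has no E/Z isomers and no acidic C–H.

Step 2
Reactants: 3 5-(4-methoxybenzylidene)-2,2-dimethyl-1,3-dioxane-4,6-dione; 4 methyl 4-oxobutanoate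
Product: 5 methyl (3S,4S)-4-(2,2-dimethyl-4,6-dioxo-1,3-dioxan-5-yl)-3-formyl-4-(4-methoxyphenyl)butanoate
Conditions: 4 (3 equiv), (R)-2-[diphenyl(trimethylsilyloxy)methyl]pyrrolidine (10 mol%), toluene, 0 °C
Reagents that add atoms: none
Why: Enamine-catalysed Michael addition of an aldehyde to an alkylidene malonate-type acceptor, in which the E-enamine of 4 is shielded on one face by the CPh2(OSiMe3) group and should add through the synclinal acyclic transition state, so that C3 and C4 are set together as the syn adduct in the sense established for nitroalkene and alkylidene malonate acceptors.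

Step 3
Reactants: 5 methyl (3S,4S)-4-(2,2-dimethyl-4,6-dioxo-1,3-dioxan-5-yl)-3-formyl-4-(4-methoxyphenyl)butanoate
Product: 6 (2S,3S)-3-(2,2-dimethyl-4,6-dioxo-1,3-dioxan-5-yl)-2-(2-methoxy-2-oxoethyl)-3-(4-methoxyphenyl)propanoic acid
Conditions: NaClO2, NaH2PO4, 2-methylbut-2-ene, t-BuOH/H2O, 0 °C
Reagents that add atoms: NaClO2 (sodium chlorite), [Na+].[O-]Cl=O
Why: Pinnick oxidation takes the crude aldehyde to the acid at once, so that the enolisable C3 centre is secured, while the alkene scavenger removes hypochlorous acid before it can chlorinate the anisyl ring or the dione C–H.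

Step 4
Reactants: 6 (2S,3S)-3-(2,2-dimethyl-4,6-dioxo-1,3-dioxan-5-yl)-2-(2-methoxy-2-oxoethyl)-3-(4-methoxyphenyl)propanoic acid
Product: 7 1-tert-butyl 4-methyl (2S)-2-[(S)-(2,2-dimethyl-4,6-dioxo-1,3-dioxan-5-yl)(4-methoxyphenyl)methyl]butanedioate
Conditions: tert-butyl 2,2,2-trichloroacetimidate (2.5 equiv), CH2Cl2/cyclohexane, rt
Reagents that add atoms: tert-butyl 2,2,2-trichloroacetimidate, CC(C)(C)OC(=N)C(Cl)(Cl)Cl
Why: Imidate tert-butylation of a carboxylic acid, promoted by the acid itself, installs the hindered ester at C2 that must later stay out of the Claisen manifold; the dione C–H can at most be O-alkylated reversibly.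

Step 5
Reactants: 7 1-tert-butyl 4-methyl (2S)-2-[(S)-(2,2-dimethyl-4,6-dioxo-1,3-dioxan-5-yl)(4-methoxyphenyl)methyl]butanedioate
Product: 8 (3S,4S)-4-(tert-butoxycarbonyl)-6-methoxy-2-(methoxycarbonyl)-3-(4-methoxyphenyl)-6-oxohexanoic acid (C2 epimers)
Conditions: MeOH, 65 °C
Reagents that add atoms: methanol, CO
Why: Alcoholysis of a 5-monosubstituted Meldrum's acid opens the ring at one carbonyl with loss of acetone and gives the malonic half ester, which does not decarboxylate at this temperature, under neutral conditions that leave the tert-butyl ester and C3 untouched.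

Step 6
Reactants: 9 tert-butyl 3-oxobutanoate
Product: 10 tert-butyl 3-(trimethylsilyloxy)but-2-enoate
Conditions: Me3SiCl, Et3N, pentane, rt
Reagents that add atoms: chlorotrimethylsilane, C[Si](C)(C)Cl
Why: O-silylation of the enol of a β-keto ester by silyl chloride and amine is the standard first stage towards a 1,3-bis(silyloxy)diene.

Step 7
Reactants: 10 tert-butyl 3-(trimethylsilyloxy)but-2-enoate
Product: 12 1-tert-butoxy-1,3-bis(trimethylsilyloxy)buta-1,3-diene, via lithium dienolate 11 (not isolated)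
Conditions: LiN(iPr)2, THF, −78 °C; Me3SiCl, −78 → 0 °C
Reagents that add atoms: chlorotrimethylsilane, C[Si](C)(C)Cl
Why: Kinetic γ-deprotonation of the silyloxy enoate and O-silylation of the dienolate is the established preparation of acetoacetate-derived bis-silyl dienol ethers.

Step 8
Reactants: 8 (3S,4S)-4-(tert-butoxycarbonyl)-6-methoxy-2-(methoxycarbonyl)-3-(4-methoxyphenyl)-6-oxohexanoic acid; 12 1-tert-butoxy-1,3-bis(trimethylsilyloxy)buta-1,3-diene
Product: 15 7-tert-butyl 1-methyl 2-[(1S,2S)-2-(tert-butoxycarbonyl)-4-methoxy-1-(4-methoxyphenyl)-4-oxobutyl]-3,5-dioxoheptanedioate, via acid chloride 13 (not isolated), via silyl enol ether 14 (not isolated)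
Conditions: 1-chloro-N,N,2-trimethylprop-1-en-1-amine, CH2Cl2, 0 °C; then 12, −78 → 0 °C; aq. NaHCO3
Reagents that add atoms: none
Why: The α-chloroenamine makes the acid chloride under neutral conditions that spare tert-butyl esters, and bis-silyl dienol ethers are C-acylated by acid chlorides at their terminal carbon (vinylogous Mukaiyama-type acylation) to give 3,5-dioxo esters after desilylation, with no base present that could deprotonate the malonyl C–H.

Step 9
Reactants: 15 7-tert-butyl 1-methyl 2-[(1S,2S)-2-(tert-butoxycarbonyl)-4-methoxy-1-(4-methoxyphenyl)-4-oxobutyl]-3,5-dioxoheptanedioate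
Product: 17 tert-butyl 3-[(1R,2S)-2-(tert-butoxycarbonyl)-4-methoxy-1-(4-methoxyphenyl)-4-oxobutyl]-2,4,6-trihydroxybenzoate, via cyclohexanetrione 16 (not isolated)
Conditions: Mg(OMe)2 (4 equiv), MeOH, 50 °C; then 1 M HCl, 0 °C
Reagents that add atoms: none
Why: As its magnesium chelate the chain should be enolised at chain C4 and C6 (chain C2 is spared because its enolate would suffer allylic strain against the branched substituent), and chain C6, activated by the C5 ketone and the C7 tert-butyl ester, adds to the C1 methyl ester carbonyl; loss of methoxide gives trione 16, whose tautomerisation to phloroglucinol 17 makes the C-acylation irreversible. The closest known reaction type is the biomimetic Claisen (Dieckmann) cyclisation of 3,5-dioxo diesters and 3,5,7-trioxo esters to phloroglucinol carboxylates and acylphloroglucinols, for which a magnesium alkoxide is the classical template. The carbocycle of ring A closes in the 6-exo-trig mode, and the new bond is the one that becomes C5–C6 of the target (the two oxygens flanking C4a become equivalent once the ring ester is removed). No stereocentre is formed: C3 and C4 lie outside every 1,3-dicarbonyl unit and keep their configuration, and the stereorandom malonate carbon becomes arene carbon C4a. The step needs chemoselectivity among the possible acylations, and the substrate secures it: closure of chain C2 onto C7 would give a quaternary trione that cannot aromatise and is further blocked by the tert-butyl ester, the tert-butyl ester at target C2 resists attack by chain C4, the distal methyl ester could only be reached through a five-membered ring with a quaternary centre or a seven-membered ring, and O-acylation to the 4-hydroxy-2-pyranone is reversed by magnesium methoxide, so aromatisation drains the equilibria into 17.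

Step 10
Reactants: 17 tert-butyl 3-[(1R,2S)-2-(tert-butoxycarbonyl)-4-methoxy-1-(4-methoxyphenyl)-4-oxobutyl]-2,4,6-trihydroxybenzoate
Product: 18 tert-butyl 3-[(1R,2S)-2-(tert-butoxycarbonyl)-4-methoxy-1-(4-methoxyphenyl)-4-oxobutyl]-2,4,6-trimethoxybenzoate
Conditions: Me2SO4, K2CO3, acetone, 56 °C
Reagents that add atoms: dimethyl sulfate, COS(=O)(=O)OC
Why: Williamson O-methylation of the three phenols, in which the ring ester suppresses the C-methylation typical of phloroglucinols and the hindered tert-butyl ester at C2 should not be attacked by the neighbouring phenoxide before it is capped.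

Step 11
Reactants: 18 tert-butyl 3-[(1R,2S)-2-(tert-butoxycarbonyl)-4-methoxy-1-(4-methoxyphenyl)-4-oxobutyl]-2,4,6-trimethoxybenzoate
Product: 19 (3S,4R)-3-(tert-butoxycarbonyl)-4-[3-(tert-butoxycarbonyl)-2,4,6-trimethoxyphenyl]-4-(4-methoxyphenyl)butanoic acid
Conditions: LiOH, THF/H2O, 0 °C → rt; then 1 M HCl to pH 3, 0 °C
Reagents that add atoms: LiOH (lithium hydroxide), [Li+].[OH-]
Why: Saponification should touch only the unhindered primary methyl ester at C2', since both tert-butyl esters are inert to hydroxide and C3 is not enolised under these conditions.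

Step 12
Reactants: 19 (3S,4R)-3-(tert-butoxycarbonyl)-4-[3-(tert-butoxycarbonyl)-2,4,6-trimethoxyphenyl]-4-(4-methoxyphenyl)butanoic acid; 20 (S)-4-benzyl-1,3-oxazolidin-2-one
Product: 22 tert-butyl 3-[(1R,2S)-4-[(4S)-4-benzyl-2-oxo-1,3-oxazolidin-3-yl]-2-(tert-butoxycarbonyl)-1-(4-methoxyphenyl)-4-oxobutyl]-2,4,6-trimethoxybenzoate, via mixed pivalic anhydride 21 (not isolated)
Conditions: t-BuCOCl, Et3N, THF, −20 °C; then 20, LiCl, −20 °C → rt
Reagents that add atoms: none
Why: N-Acylation of the oxazolidinone through the mixed pivalic anhydride (LiCl/Et3N variant) is routine for succinic half esters carrying a tert-butyl ester and gives the imide whose α-CH2 (C3') is now the most acidic C–H of the molecule.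

Step 13
Reactants: 23 1,2,3,4-tetramethoxybenzene
Product: 26 2,3,4,5-tetramethoxyphenol, via aryllithium 24 (not isolated), via dimethyl arylboronate 25 (not isolated)
Conditions: n-BuLi, TMEDA, THF, 0 °C; B(OMe)3, −78 °C → rt; AcOH, 30% H2O2, 0 °C → rt
Reagents that add atoms: hydrogen peroxide, OO
Why: Methoxy-directed ortho-lithiation (both aryl C–H are equivalent), borylation and oxidative C–B to C–O conversion deliver the phenol with a single free ortho position.

Step 14
Reactants: 26 2,3,4,5-tetramethoxyphenol; 1 4-methoxybenzaldehyde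
Product: 28 2,3,4,5-tetramethoxy-6-[(4-methoxyphenyl)(4-methylbenzenesulfonyl)methyl]phenol (racemic), via benzhydrol 27 (not isolated)
Conditions: sodium 4-methylbenzenesulfinate, HCO2H/H2O (1:1), rt
Reagents that add atoms: sodium 4-methylbenzenesulfinate, [Na+].[O-]S(=O)c1ccc(C)cc1
Why: Three-component sulfonylalkylation of an electron-rich phenol, in which the only free ortho carbon is hydroxyalkylated, the benzhydrol ionises in acid and sulfinate captures the methide at sulfur, gives a bench-stable ortho-quinone methide precursor.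

Step 15
Reactants: 22 tert-butyl 3-[(1R,2S)-4-[(4S)-4-benzyl-2-oxo-1,3-oxazolidin-3-yl]-2-(tert-butoxycarbonyl)-1-(4-methoxyphenyl)-4-oxobutyl]-2,4,6-trimethoxybenzoate; 28 2,3,4,5-tetramethoxy-6-[(4-methoxyphenyl)(4-methylbenzenesulfonyl)methyl]phenol
Product: 32 tert-butyl 3-{(1R,2R)-3-tert-butoxy-1-(4-methoxyphenyl)-3-oxo-2-[(3S,4R)-5,6,7,8-tetramethoxy-4-(4-methoxyphenyl)-2-oxo-3,4-dihydro-2H-chromen-3-yl]propyl}-2,4,6-trimethoxybenzoate, via sodium enolate 29 (not isolated), via ortho-quinone methide 30 (not isolated), via Michael adduct phenoxide 31 (not isolated)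
Conditions: 22, NaN(SiMe3)2 (1.05 equiv), THF, −78 °C; 28 + NaN(SiMe3)2 (1.0 equiv), THF, −78 → 0 °C, cannulated in at −78 °C; −78 → −30 °C; AcOH, −78 °C
Reagents that add atoms: none
Why: Proposed new method: the sodium-chelated Z-enolate 29 should add to the methide carbon of 30 (formed when the phenoxide of 28 expels sulfinate) on the enolate face left open by the benzyl group of the (S)-auxiliary, which sets C3' as S and is reinforced by C3, whose large diarylmethyl group lies anti to the incoming carbon when C3–H eclipses the enolate; a compact transition state in which Na bridges the enolate and methide oxygens and the aryl group of the E-methide points outward should set C4' as R, cis to the C3'–C3 bond, after which the phenoxide of 31 attacks the imide carbonyl in a 6-exo-trig lactonisation that expels the auxiliary; the closest known reaction types are the alkylation and Michael addition of chelated N-acyloxazolidinone enolates and the Michael addition–lactonisation of ester enolate equivalents with ortho-quinone methides to 3,4-disubstituted dihydrocoumarins.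

Step 16
Reactants: 32 tert-butyl 3-{(1R,2R)-3-tert-butoxy-1-(4-methoxyphenyl)-3-oxo-2-[(3S,4R)-5,6,7,8-tetramethoxy-4-(4-methoxyphenyl)-2-oxo-3,4-dihydro-2H-chromen-3-yl]propyl}-2,4,6-trimethoxybenzoate
Product: 34 (2R,3R)-3-(4-methoxyphenyl)-2-[(3S,4R)-5,6,7,8-tetramethoxy-4-(4-methoxyphenyl)-2-oxo-3,4-dihydro-2H-chromen-3-yl]-3-(2,4,6-trimethoxyphenyl)propanoic acid, via diacid 33 (not isolated)
Conditions: CF3CO2H/CH2Cl2 (1:1), 0 °C → rt, N2 sweep; then 40 °C
Reagents that add atoms: none
Why: Acidolysis removes both tert-butyl esters as isobutene, and the resulting 2,4,6-trialkoxybenzoic acid should protodecarboxylate by ipso protonation in the same acid, while lactone B and the four stereocentres, which are only base-labile, are left alone.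

Step 17
Reactants: 34 (2R,3R)-3-(4-methoxyphenyl)-2-[(3S,4R)-5,6,7,8-tetramethoxy-4-(4-methoxyphenyl)-2-oxo-3,4-dihydro-2H-chromen-3-yl]-3-(2,4,6-trimethoxyphenyl)propanoic acid
Product: 36 (3R,4R)-5,7-dihydroxy-4-(4-hydroxyphenyl)-3-[(3S,4R)-5,6,7,8-tetrahydroxy-4-(4-hydroxyphenyl)-2-oxo-3,4-dihydro-2H-chromen-3-yl]-3,4-dihydro-2H-chromen-2-one, via hydroxy acid 35 (not isolated)
Conditions: BBr3 (20 equiv), CH2Cl2, −78 °C → rt; then degassed H2O, 0 °C → rt
Reagents that add atoms: none
Why: BBr3 ether cleavage frees all nine phenols, and the C2 acid should then acylate either of the two equivalent ortho hydroxyls of ring A (6-exo-trig lactonisation, helped by the fully substituted chain), which closes lactone A with the trans C3/C4 relationship fixed since step 2 and, in the absence of base, leaves the cis C3'/C4' relationship of lactone B untouched.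

**Compound list**

1 | 4-methoxybenzaldehyde | COc1ccc(C=O)cc1 | starting material
2 | Meldrum's acid (2,2-dimethyl-1,3-dioxane-4,6-dione) | CC1(C)OC(=O)CC(=O)O1 | starting material
3 | 5-(4-methoxybenzylidene)-2,2-dimethyl-1,3-dioxane-4,6-dione | COc1ccc(C=C2C(=O)OC(C)(C)OC2=O)cc1 | intermediate
4 | methyl 4-oxobutanoate | COC(=O)CCC=O | starting material
5 | methyl (3S,4S)-4-(2,2-dimethyl-4,6-dioxo-1,3-dioxan-5-yl)-3-formyl-4-(4-methoxyphenyl)butanoate | CC1(C)OC(=O)C(C(=O)O1)[C@@H](c1ccc(OC)cc1)[C@@H](C=O)CC(=O)OC | intermediate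
6 | (2S,3S)-3-(2,2-dimethyl-4,6-dioxo-1,3-dioxan-5-yl)-2-(2-methoxy-2-oxoethyl)-3-(4-methoxyphenyl)propanoic acid | CC1(C)OC(=O)C(C(=O)O1)[C@@H](c1ccc(OC)cc1)[C@@H](C(=O)O)CC(=O)OC | intermediate
7 | 1-tert-butyl 4-methyl (2S)-2-[(S)-(2,2-dimethyl-4,6-dioxo-1,3-dioxan-5-yl)(4-methoxyphenyl)methyl]butanedioate | CC1(C)OC(=O)C(C(=O)O1)[C@@H](c1ccc(OC)cc1)[C@@H](C(=O)OC(C)(C)C)CC(=O)OC | intermediate
8 | (3S,4S)-4-(tert-butoxycarbonyl)-6-methoxy-2-(methoxycarbonyl)-3-(4-methoxyphenyl)-6-oxohexanoic acid, mixture of C2 epimers | OC(=O)C(C(=O)OC)[C@@H](c1ccc(OC)cc1)[C@@H](C(=O)OC(C)(C)C)CC(=O)OC | intermediate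
9 | tert-butyl 3-oxobutanoate | CC(=O)CC(=O)OC(C)(C)C | starting material
10 | tert-butyl 3-(trimethylsilyloxy)but-2-enoate | CC(O[Si](C)(C)C)=CC(=O)OC(C)(C)C | intermediate
11 | lithium dienolate of 10 (formed in the flask) | C=C(O[Si](C)(C)C)C=C(O[Li])OC(C)(C)C | intermediate
12 | 1-tert-butoxy-1,3-bis(trimethylsilyloxy)buta-1,3-diene | C=C(O[Si](C)(C)C)C=C(O[Si](C)(C)C)OC(C)(C)C | intermediate
13 | acid chloride of 8 (formed in the flask; configuration as in 8) | ClC(=O)C(C(=O)OC)[C@@H](c1ccc(OC)cc1)[C@@H](C(=O)OC(C)(C)C)CC(=O)OC | intermediate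
14 | 5-O-trimethylsilyl enol ether of 15 (formed in the flask; configuration as in 15) | CC(C)(C)OC(=O)C=C(O[Si](C)(C)C)CC(=O)C(C(=O)OC)[C@@H](c1ccc(OC)cc1)[C@@H](C(=O)OC(C)(C)C)CC(=O)OC | intermediate
15 | 7-tert-butyl 1-methyl 2-[(1S,2S)-2-(tert-butoxycarbonyl)-4-methoxy-1-(4-methoxyphenyl)-4-oxobutyl]-3,5-dioxoheptanedioate, mixture of C2 epimers | CC(C)(C)OC(=O)CC(=O)CC(=O)C(C(=O)OC)[C@@H](c1ccc(OC)cc1)[C@@H](C(=O)OC(C)(C)C)CC(=O)OC | intermediate
16 | tert-butyl 2,4,6-trioxocyclohexane-1-carboxylate carrying at C3 the side chain of 15 in unchanged configuration (formed in the flask) | CC(C)(C)OC(=O)C1C(=O)CC(=O)C(C1=O)[C@@H](c1ccc(OC)cc1)[C@@H](C(=O)OC(C)(C)C)CC(=O)OC | intermediate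
17 | tert-butyl 3-[(1R,2S)-2-(tert-butoxycarbonyl)-4-methoxy-1-(4-methoxyphenyl)-4-oxobutyl]-2,4,6-trihydroxybenzoate | CC(C)(C)OC(=O)c1c(O)cc(O)c(c1O)[C@@H](c1ccc(OC)cc1)[C@@H](C(=O)OC(C)(C)C)CC(=O)OC | intermediate
18 | tert-butyl 3-[(1R,2S)-2-(tert-butoxycarbonyl)-4-methoxy-1-(4-methoxyphenyl)-4-oxobutyl]-2,4,6-trimethoxybenzoate | CC(C)(C)OC(=O)c1c(OC)cc(OC)c(c1OC)[C@@H](c1ccc(OC)cc1)[C@@H](C(=O)OC(C)(C)C)CC(=O)OC | intermediate
19 | (3S,4R)-3-(tert-butoxycarbonyl)-4-[3-(tert-butoxycarbonyl)-2,4,6-trimethoxyphenyl]-4-(4-methoxyphenyl)butanoic acid | CC(C)(C)OC(=O)c1c(OC)cc(OC)c(c1OC)[C@@H](c1ccc(OC)cc1)[C@@H](C(=O)OC(C)(C)C)CC(=O)O | intermediate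
20 | (S)-4-benzyl-1,3-oxazolidin-2-one | O=C1OC[C@H](Cc2ccccc2)N1 | starting material
21 | mixed anhydride of 19 and pivalic acid (formed in the flask; configuration as in 19) | CC(C)(C)OC(=O)c1c(OC)cc(OC)c(c1OC)[C@@H](c1ccc(OC)cc1)[C@@H](C(=O)OC(C)(C)C)CC(=O)OC(=O)C(C)(C)C | intermediate
22 | tert-butyl 3-[(1R,2S)-4-[(4S)-4-benzyl-2-oxo-1,3-oxazolidin-3-yl]-2-(tert-butoxycarbonyl)-1-(4-methoxyphenyl)-4-oxobutyl]-2,4,6-trimethoxybenzoate | CC(C)(C)OC(=O)c1c(OC)cc(OC)c(c1OC)[C@@H](c1ccc(OC)cc1)[C@@H](C(=O)OC(C)(C)C)CC(=O)N1C(=O)OC[C@@H]1Cc1ccccc1 | intermediate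
23 | 1,2,3,4-tetramethoxybenzene | COc1ccc(OC)c(OC)c1OC | starting material
24 | 2,3,4,5-tetramethoxyphenyllithium (formed in the flask) | [Li]c1cc(OC)c(OC)c(OC)c1OC | intermediate
25 | dimethyl (2,3,4,5-tetramethoxyphenyl)boronate (formed in the flask) | COB(OC)c1cc(OC)c(OC)c(OC)c1OC | intermediate
26 | 2,3,4,5-tetramethoxyphenol | Oc1cc(OC)c(OC)c(OC)c1OC | intermediate
27 | 2-[hydroxy(4-methoxyphenyl)methyl]-3,4,5,6-tetramethoxyphenol, racemic (formed in the flask) | COc1ccc(cc1)C(O)c1c(O)c(OC)c(OC)c(OC)c1OC | intermediate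
28 | 2,3,4,5-tetramethoxy-6-[(4-methoxyphenyl)(4-methylbenzenesulfonyl)methyl]phenol, racemic | COc1ccc(cc1)C(c1c(O)c(OC)c(OC)c(OC)c1OC)S(=O)(=O)c1ccc(C)cc1 | intermediate
29 | sodium (Z)-enolate of imide 22 (formed in the flask; C4 and C3 as in 22) | CC(C)(C)OC(=O)c1c(OC)cc(OC)c(c1OC)[C@@H](c1ccc(OC)cc1)[C@@H](C(=O)OC(C)(C)C)/C=C(\O[Na])N1C(=O)OC[C@@H]1Cc1ccccc1 | intermediate
30 | (E)-6-(4-methoxybenzylidene)-2,3,4,5-tetramethoxycyclohexa-2,4-dien-1-one (formed in the flask) | COc1ccc(/C=C2/C(=O)C(OC)=C(OC)C(OC)=C2OC)cc1 | intermediate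
31 | sodium phenoxide of the open Michael adduct, imide still attached, C4 R, C3 R, C3' S, C4' R (formed in the flask) | CC(C)(C)OC(=O)c1c(OC)cc(OC)c(c1OC)[C@@H](c1ccc(OC)cc1)[C@@H](C(=O)OC(C)(C)C)[C@@H](C(=O)N1C(=O)OC[C@@H]1Cc1ccccc1)[C@H](c1ccc(OC)cc1)c1c(O[Na])c(OC)c(OC)c(OC)c1OC | intermediate
32 | tert-butyl 3-{(1R,2R)-3-tert-butoxy-1-(4-methoxyphenyl)-3-oxo-2-[(3S,4R)-5,6,7,8-tetramethoxy-4-(4-methoxyphenyl)-2-oxo-3,4-dihydro-2H-chromen-3-yl]propyl}-2,4,6-trimethoxybenzoate | CC(C)(C)OC(=O)c1c(OC)cc(OC)c(c1OC)[C@@H](c1ccc(OC)cc1)[C@@H](C(=O)OC(C)(C)C)[C@H]1C(=O)Oc2c(OC)c(OC)c(OC)c(OC)c2[C@H]1c1ccc(OC)cc1 | intermediate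
33 | diacid from 32 after loss of both tert-butyl groups (formed in the flask; configuration as in 32) | OC(=O)c1c(OC)cc(OC)c(c1OC)[C@@H](c1ccc(OC)cc1)[C@@H](C(=O)O)[C@H]1C(=O)Oc2c(OC)c(OC)c(OC)c(OC)c2[C@H]1c1ccc(OC)cc1 | intermediate
34 | (2R,3R)-3-(4-methoxyphenyl)-2-[(3S,4R)-5,6,7,8-tetramethoxy-4-(4-methoxyphenyl)-2-oxo-3,4-dihydro-2H-chromen-3-yl]-3-(2,4,6-trimethoxyphenyl)propanoic acid | COc1cc(OC)c(c(OC)c1)[C@@H](c1ccc(OC)cc1)[C@@H](C(=O)O)[C@H]1C(=O)Oc2c(OC)c(OC)c(OC)c(OC)c2[C@H]1c1ccc(OC)cc1 | intermediate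
35 | fully demethylated hydroxy acid, lactone A still open (formed in the flask; configuration as in 34) | Oc1cc(O)c(c(O)c1)[C@@H](c1ccc(O)cc1)[C@@H](C(=O)O)[C@H]1C(=O)Oc2c(O)c(O)c(O)c(O)c2[C@H]1c1ccc(O)cc1 | intermediate
36 | (3R,4R)-5,7-dihydroxy-4-(4-hydroxyphenyl)-3-[(3S,4R)-5,6,7,8-tetrahydroxy-4-(4-hydroxyphenyl)-2-oxo-3,4-dihydro-2H-chromen-3-yl]-3,4-dihydro-2H-chromen-2-one | O=C1Oc2cc(O)cc(O)c2[C@@H](c2ccc(O)cc2)[C@@H]1[C@H]1C(=O)Oc2c(O)c(O)c(O)c(O)c2[C@H]1c1ccc(O)cc1 | target

**Step count and risks**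

Total steps: 17. Longest linear sequence: 13 (steps 1–5, 8–12, 15–17).

Step 15 (labelled as a new method).
- What may go wrong: the methide may be attacked through an open transition state or as its Z isomer, so that facial selectivity at C4' is poor and a C4' epimer forms that cannot be corrected later. Bond formation between the two crowded carbons may be slower than re-addition of sulfinate or self-condensation of the methide. The oxazolidinone anion released on lactonisation may epimerise C3' to the trans lactone.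
- Fallback, known reactions only, from 19 back to 32: phenol 26 is O-acylated with 4-methoxybenzoyl chloride (Et3N, CH2Cl2) to 2,3,4,5-tetramethoxyphenyl 4-methoxybenzoate F1. A Fries rearrangement (TiCl4, CH2Cl2) moves the acyl group to the only free ortho carbon and gives (2-hydroxy-3,4,5,6-tetramethoxyphenyl)(4-methoxyphenyl)methanone F2. Acid 19 is esterified with F2 (EDC, DMAP) to the 2-aroylphenyl ester F3. LiN(SiMe3)2 enolises only the CH2 next to the aryl ester, and intramolecular aldol addition to the ketone gives the 4-hydroxy lactone F4, which is dehydrated (MeSO2Cl, Et3N) to the 3,4-disubstituted coumarin F5. Hydrogenation over Pd/C adds both hydrogens to one face of the C3'=C4' bond, so the cis relationship follows from the mechanism; the face should be the one away from the diarylmethyl group at C4 when C3–H eclipses the coumarin plane, which leads to 32.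

Step 2.
- What may go wrong: the acidic adduct may hold the amine catalyst as a cyclic aminal and stop turnover. The amine may exchange the aldehyde component of 3 by retro-Knoevenagel reaction. Enolisation of the product aldehyde may erode the syn selectivity.
- Fallback, from 3 back to 6: mono-methyl succinate is coupled (t-BuCOCl, Et3N; LiCl) with (R)-4-benzyl-1,3-oxazolidin-2-one to methyl 4-[(4R)-4-benzyl-2-oxo-1,3-oxazolidin-3-yl]-4-oxobutanoate F6. Its chlorotitanium enolate (TiCl4, i-Pr2NEt, CH2Cl2, −78 °C) adds to 3 in an auxiliary-controlled Michael reaction to give the imide adduct F7. C3 is then fixed by the auxiliary and C4 by the chelated transition state; the C4 configuration would have to be confirmed and a C4 epimer separated. LiOH/H2O2 removes the auxiliary and gives acid 6.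

Step 9.
- What may go wrong: O-acylation to the pyranone or retro-Claisen cleavage of the chain by methoxide may outrun C-acylation at the hindered ester. The tert-butyl β-keto ester may exchange to the methyl ester on prolonged heating.
- Fallback, from 15 back to 17: DBU in toluene at rt closes 15 by O-acylation to the 4-hydroxy-2-pyranone F8, a storable form of the triketide. Mg(OMe)2 in MeOH then opens the pyranone at its lactone carbonyl to the magnesium chelate of 15, in which C-acylation and aromatisation follow (the known pyranone-to-phloroglucinol rearrangement). This separates the fast O-acylation from the slow ring closure and keeps the concentration of free methoxide low.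

Further compounds

F1 | step 15 | 2,3,4,5-tetramethoxyphenyl 4-methoxybenzoate | COc1ccc(cc1)C(=O)Oc1cc(OC)c(OC)c(OC)c1OC
F2 | step 15 | (2-hydroxy-3,4,5,6-tetramethoxyphenyl)(4-methoxyphenyl)methanone | COc1ccc(cc1)C(=O)c1c(O)c(OC)c(OC)c(OC)c1OC
F3 | step 15 | 2-(4-methoxybenzoyl)-3,4,5,6-tetramethoxyphenyl ester of acid 19 (C3 S, C4 R) | CC(C)(C)OC(=O)c1c(OC)cc(OC)c(c1OC)[C@@H](c1ccc(OC)cc1)[C@@H](C(=O)OC(C)(C)C)CC(=O)Oc1c(OC)c(OC)c(OC)c(OC)c1C(=O)c1ccc(OC)cc1
F4 | step 15 | 4-hydroxy-3,4-dihydrocoumarin aldol product from F3 (C3' and C4' unassigned) | CC(C)(C)OC(=O)c1c(OC)cc(OC)c(c1OC)[C@@H](c1ccc(OC)cc1)[C@@H](C(=O)OC(C)(C)C)C1C(=O)Oc2c(OC)c(OC)c(OC)c(OC)c2C1(O)c1ccc(OC)cc1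
F5 | step 15 | tert-butyl 3-{(1R,2R)-3-tert-butoxy-1-(4-methoxyphenyl)-3-oxo-2-[5,6,7,8-tetramethoxy-4-(4-methoxyphenyl)-2-oxo-2H-chromen-3-yl]propyl}-2,4,6-trimethoxybenzoate | CC(C)(C)OC(=O)c1c(OC)cc(OC)c(c1OC)[C@@H](c1ccc(OC)cc1)[C@@H](C(=O)OC(C)(C)C)C1=C(c2ccc(OC)cc2)c2c(OC)c(OC)c(OC)c(OC)c2OC1=O
F6 | step 2 | methyl 4-[(4R)-4-benzyl-2-oxo-1,3-oxazolidin-3-yl]-4-oxobutanoate | COC(=O)CCC(=O)N1C(=O)OC[C@H]1Cc1ccccc1
F7 | step 2 | methyl (3S,4S)-3-{[(4R)-4-benzyl-2-oxo-1,3-oxazolidin-3-yl]carbonyl}-4-(2,2-dimethyl-4,6-dioxo-1,3-dioxan-5-yl)-4-(4-methoxyphenyl)butanoate | CC1(C)OC(=O)C(C(=O)O1)[C@@H](c1ccc(OC)cc1)[C@@H](C(=O)N1C(=O)OC[C@H]1Cc1ccccc1)CC(=O)OC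
F8 | step 9 | tert-butyl 2-{3-[(1R,2S)-2-(tert-butoxycarbonyl)-4-methoxy-1-(4-methoxyphenyl)-4-oxobutyl]-4-hydroxy-2-oxo-2H-pyran-6-yl}acetate | O=C1OC(CC(=O)OC(C)(C)C)=CC(O)=C1[C@@H](c1ccc(OC)cc1)[C@@H](C(=O)OC(C)(C)C)CC(=O)OC
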